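## Retrosynthetic overview

1. The target is cut at the C19 ester: late O‑acylation of a 19‑hydroxy‑15‑acid with (R)‑2‑methylbutanoic acid. The C3 hydroxyl of the natural core is removed just before, by radical opening of a 3,19‑cyclic thionocarbonate.
2. Key disconnection C12–C13: a β‑nickelated crotonamide (nickel homoenolate, C13 as the nucleophile) is joined to a primary C12 iodide. This one step brings in C13–C16 and sets 13R under ligand control.
3. The C12 iodide comes from the C12 aldehyde, obtained from andrographolide by chemoselective excision of the butenolide at C12=C13.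
4. Rings: none is formed. Rings A and B, the C4/C5/C9/C10 stereocentres and the 8(17)‑methylene are taken intact from andrographolide, whose ent‑labdane core matches the target centre for centre.

Assumption: andrographolide, (E)‑N,N‑dimethylbut‑2‑enamide and (R)‑2‑methylbutanoic acid are bought as catalogue items; labdane numbering (C1–C20) is used for the core.

## Route

Step 1
Reactants: 1 andrographolide
Product: 3 (3R,4R,5S,9R,10S)-3,19-dihydroxy-13,14,15,16-tetranorlabd-8(17)-en-12-al, via 12,13-diol 2 (not isolated)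
Conditions: KMnO4 (1.2 equiv), AcOH (1.5 equiv), acetone/H2O 4:1, −35 °C; then NaIO4 (1.2 equiv), 0 → 23 °C
Reagents that add atoms: potassium permanganate, [K+].[O-][Mn](=O)(=O)=O
Why: Permanganate syn‑dihydroxylation is fastest at the electron‑poor conjugated C12=C13 alkylidene‑lactone alkene (the isolated, hindered 8(17)‑methylene reacts more slowly at low temperature), and periodate glycol cleavage (Malaprade) then excises the lactone to leave the C12 aldehyde; no stereocentre of the core is touched.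

Step 2
Reactants: 3 (3R,4R,5S,9R,10S)-3,19-dihydroxy-13,14,15,16-tetranorlabd-8(17)-en-12-al
Product: 4 (3R,4R,5S,9R,10S)-13,14,15,16-tetranorlabd-8(17)-ene-3,12,19-triol
Conditions: NaBH4, MeOH, 0 °C
Reagents that add atoms: none
Why: Plain borohydride reduction of an unhindered aldehyde; the alkene and all stereocentres are inert.

Step 3
Reactants: 4 (3R,4R,5S,9R,10S)-13,14,15,16-tetranorlabd-8(17)-ene-3,12,19-triol
Product: 5 (3R,4R,5S,9R,10S)-12-iodo-13,14,15,16-tetranorlabd-8(17)-ene-3,19-diol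
Conditions: I2 (1.2 equiv), PPh3 (1.2 equiv), imidazole (2.5 equiv), THF, 0 °C
Reagents that add atoms: iodine, II
Why: Appel‑type iodination (Garegg–Samuelsson) works by SN2 displacement of an alkoxyphosphonium, which is possible only at the unhindered primary C12 carbinol; the neopentyl C19–OH and the hindered secondary C3–OH are returned unchanged on work‑up.

Step 4
Reactants: 5 (3R,4R,5S,9R,10S)-12-iodo-13,14,15,16-tetranorlabd-8(17)-ene-3,19-diol; 6 (E)-N,N-dimethylbut-2-enamide (2 equiv)
Product: 7 (3R,4R,5S,9R,10S,13R)-3,19-dihydroxy-N,N-dimethyllabd-8(17)-en-15-amide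
Conditions: NiBr2(dme) (10 mol%), Bn-BOX ligand (12 mol%; antipode that gives 13R, fixed on a model primary iodide), (EtO)2MeSiH (3 equiv), KF (3 equiv), DMA, 0 → 23 °C
Reagents that add atoms: none
Why: NiH‑catalysed regio‑reversed asymmetric hydroalkylation of an α,β‑unsaturated amide: syn‑hydronickelation of 6 puts nickel on the β‑carbon as a five‑membered O‑chelated nickel homoenolate (C13 nucleophilic), which captures the C12 radical from iodide 5 and reductively eliminates to form C12–C13, the bis(oxazoline) ligand fixing the face of hydronickelation and hence 13R irrespective of the remote core stereocentres; free hydroxyls and the unactivated 1,1‑disubstituted alkene are tolerated by this catalyst class.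

Step 5
Reactants: 7 (3R,4R,5S,9R,10S,13R)-3,19-dihydroxy-N,N-dimethyllabd-8(17)-en-15-amide
Product: 8 3,19-O-thiocarbonyl derivative of 7 (six-membered cyclic thionocarbonate bridging O3 and O19)
Conditions: 1,1'-thiocarbonyldiimidazole (1.5 equiv), DMAP (0.2 equiv), PhMe, 80 °C
Reagents that add atoms: 1,1'-thiocarbonyldiimidazole, S=C(n1ccnc1)n1ccnc1
Why: Thiocarbonylation of the 1,3‑diol (equatorial 3‑OH, axial C19–OH, the same pair that closes andrographolide acetonides) gives the cyclic thionocarbonate with retention at C3 and C4.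

Step 6
Reactants: 8 3,19-O-thiocarbonyl derivative of 7
Product: 11 (4R,5S,9R,10S,13R)-19-hydroxylabd-8(17)-en-15-oic acid, via stannyl thiocarbonate 9 (not isolated), via hydroxy amide 10 (not isolated)
Conditions: Bu3SnH (2 equiv), AIBN (0.2 equiv), PhMe, 110 °C; then KOtBu (8 equiv), H2O (2.5 equiv), THF, 23 → 50 °C; HCl work-up to pH 3
Reagents that add atoms: tributyltin hydride, CCCC[SnH](CCCC)CCCC (tin group of 9 only); water, O (carboxyl oxygen of 11)
Why: Barton-type radical deoxygenation of a cyclic thionocarbonate: the stannyl radical adds to sulfur and β‑scission gives the secondary C3 radical in preference to the primary neopentyl C19 radical, which Bu3SnH reduces to CH2, and the anhydrous‑hydroxide (KOtBu/H2O) treatment then cleaves both the S‑stannyl thiocarbonate and the tertiary amide; C13 is β to the carbonyl and cannot epimerise.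

Step 7
Reactants: 11 (4R,5S,9R,10S,13R)-19-hydroxylabd-8(17)-en-15-oic acid; 12 (R)-2-methylbutanoic acid (3 equiv)
Product: 15 (4R,5S,9R,10S,13R)-19-[(2R)-2-methylbutanoyloxy]labd-8(17)-en-15-oic acid, via acid chloride 13 (not isolated), via mixed anhydride 14 (not isolated)
Conditions: 12, (COCl)2 (3 equiv), DMF (cat.), CH2Cl2, 0 → 23 °C, evaporate; then 11, pyridine, DMAP (0.1 equiv), 0 → 23 °C; then NaHCO3, THF/H2O, 23 °C
Reagents that add atoms: oxalyl chloride, O=C(Cl)C(Cl)=O (chlorine of 13 only); water, O (hydrolysis of 14)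
Why: DMAP‑catalysed O‑acylation of the primary C19 alcohol by the preformed acid chloride, with pyridine as the only base so that no ketene forms and C2' stays R; the C15 mixed anhydride formed alongside is hydrolysed by bicarbonate while the hindered neopentyl ester survives.

## Compound list

1 | andrographolide, (3E,4S)-3-{2-[(1R,4aS,5R,6R,8aS)-6-hydroxy-5-(hydroxymethyl)-5,8a-dimethyl-2-methylidenedecahydronaphthalen-1-yl]ethylidene}-4-hydroxyoxolan-2-one | C=C1CC[C@@H]2[C@](C)(CO)[C@H](O)CC[C@@]2(C)[C@@H]1C/C=C1/C(=O)OC[C@H]1O | starting material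
2 | 12,13-dihydroxy-12,13-dihydroandrographolide (syn glycol, C12/C13 configuration not controlled) | C=C1CC[C@@H]2[C@](C)(CO)[C@H](O)CC[C@@]2(C)[C@@H]1CC(O)C1(O)C(=O)OC[C@H]1O | intermediate (not isolated)
3 | (3R,4R,5S,9R,10S)-3,19-dihydroxy-13,14,15,16-tetranorlabd-8(17)-en-12-al | C=C1CC[C@@H]2[C@](C)(CO)[C@H](O)CC[C@@]2(C)[C@@H]1CC=O | intermediate
4 | (3R,4R,5S,9R,10S)-13,14,15,16-tetranorlabd-8(17)-ene-3,12,19-triol | C=C1CC[C@@H]2[C@](C)(CO)[C@H](O)CC[C@@]2(C)[C@@H]1CCO | intermediate
5 | (3R,4R,5S,9R,10S)-12-iodo-13,14,15,16-tetranorlabd-8(17)-ene-3,19-diol | C=C1CC[C@@H]2[C@](C)(CO)[C@H](O)CC[C@@]2(C)[C@@H]1CCI | intermediate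
6 | (E)-N,N-dimethylbut-2-enamide | C/C=C/C(=O)N(C)C | starting material
7 | (3R,4R,5S,9R,10S,13R)-3,19-dihydroxy-N,N-dimethyllabd-8(17)-en-15-amide | C=C1CC[C@@H]2[C@](C)(CO)[C@H](O)CC[C@@]2(C)[C@@H]1CC[C@@H](C)CC(=O)N(C)C | intermediate
8 | 3,19-O-thiocarbonyl derivative of 7 (cyclic thionocarbonate, O3–C(=S)–O19) | C=C1CC[C@@H]2[C@]3(C)COC(=S)O[C@@H]3CC[C@@]2(C)[C@@H]1CC[C@@H](C)CC(=O)N(C)C | intermediate
9 | (4R,5S,9R,10S,13R)-N,N-dimethyl-19-{[(tributylstannyl)sulfanyl]carbonyloxy}labd-8(17)-en-15-amide | C=C1CC[C@@H]2[C@](C)(COC(=O)S[Sn](CCCC)(CCCC)CCCC)CCC[C@@]2(C)[C@@H]1CC[C@@H](C)CC(=O)N(C)C | intermediate (not isolated)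
10 | (4R,5S,9R,10S,13R)-19-hydroxy-N,N-dimethyllabd-8(17)-en-15-amide | C=C1CC[C@@H]2[C@](C)(CO)CCC[C@@]2(C)[C@@H]1CC[C@@H](C)CC(=O)N(C)C | intermediate (not isolated)
11 | (4R,5S,9R,10S,13R)-19-hydroxylabd-8(17)-en-15-oic acid | C=C1CC[C@@H]2[C@](C)(CO)CCC[C@@]2(C)[C@@H]1CC[C@@H](C)CC(=O)O | intermediate
12 | (R)-2-methylbutanoic acid | CC[C@@H](C)C(=O)O | starting material
13 | (R)-2-methylbutanoyl chloride | CC[C@@H](C)C(=O)Cl | intermediate (not isolated)
14 | mixed anhydride of 15 (C15 carboxyl) with (R)-2-methylbutanoic acid | C=C1CC[C@@H]2[C@](C)(COC(=O)[C@H](C)CC)CCC[C@@]2(C)[C@@H]1CC[C@@H](C)CC(=O)OC(=O)[C@H](C)CC | intermediate (not isolated)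
15 | (4R,5S,9R,10S,13R)-19-[(2R)-2-methylbutanoyloxy]labd-8(17)-en-15-oic acid (CNP0365997.1) | C=C1CC[C@@H]2[C@](C)(COC(=O)[C@H](C)CC)CCC[C@@]2(C)[C@@H]1CC[C@@H](C)CC(=O)O | target

## Step count and risks

Total steps: 7. Longest linear sequence: 7 (from andrographolide 1; compounds 6 and 12 are bought).

The three steps most likely to fail:

**Step 1 (chemoselective cleavage of C12=C13 beside the 8(17)-methylene).** If permanganate attacks the exocyclic alkene competitively, the lactone can be excised without any alkene oxidation. Setting out from 1, activated MnO2 (CH2Cl2/acetone, 23 °C) oxidises only the allylic 14‑OH to give 14‑dehydroandrographolide F1, an alkylidene‑tetronic acid. As a Knoevenagel‑type adduct it undergoes retro‑Knoevenagel hydrolysis (H2O/THF, cat. pyrrolidine/AcOH, 40 °C), releasing tetronic acid and coming back to the route at aldehyde 3.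

**Step 4 (NiH homoenolate coupling: β‑regiochemistry, 13R control, free diol, possible reduction of the iodide).** If regio‑ or enantiocontrol is poor, C13 is brought in with a stoichiometric chiral homoenolate equivalent. Setting out from 5, the diol is masked with 2,2‑dimethoxypropane/PPTS as the acetonide iodide F2. The reagent tert‑butyl N‑[(E)‑but‑2‑enyl]‑N‑(4‑methoxyphenyl)carbamate F3 (from N‑Boc‑4‑methoxyaniline, NaH and (E)‑crotyl bromide) is lithiated with n‑BuLi/sparteine (antipode chosen for 13R) in toluene at −78 °C and alkylated at its γ‑carbon by F2 to give the (Z)‑enecarbamate F4. Aqueous HCl/THF hydrolyses enecarbamate and acetonide to the dihydroxy aldehyde F5, NaClO2/NaH2PO4/2‑methyl‑2‑butene gives the dihydroxy acid F6, and EDC·HCl/HOBt/Me2NH comes back to the route at amide 7.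

**Step 6 (regioselective ring opening of the cyclic thionocarbonate, then amide hydrolysis in the same pot).** If fragmentation also gives the C19 radical, or the telescoped hydrolysis is sluggish, the C3 oxygen is removed as an acyclic xanthate. Setting out from 7, TBSCl/imidazole silylates only the primary 19‑OH to give the silyl ether F7. NaH, CS2, then MeI give the 3‑O‑(S‑methyl dithiocarbonate) F8, and Bu3SnH/AIBN (Barton–McCombie) gives the 3‑deoxy silyl ether F9. TBAF comes back to the route at hydroxy amide 10, which is hydrolysed with KOtBu/H2O as in step 6 to 11.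

Further compounds
F1 | step 1 | 14-dehydroandrographolide, (E)-3-alkylidene-oxolane-2,4-dione with the 3,19-diol core of 1 | C=C1CC[C@@H]2[C@](C)(CO)[C@H](O)CC[C@@]2(C)[C@@H]1C/C=C1/C(=O)OCC1=O
F2 | step 4 | 3,19-O-isopropylidene acetal of iodide 5 | C=C1CC[C@@H]2[C@]3(C)COC(C)(C)O[C@@H]3CC[C@@]2(C)[C@@H]1CCI
F3 | step 4 | tert-butyl N-[(E)-but-2-enyl]-N-(4-methoxyphenyl)carbamate | C/C=C/CN(C(=O)OC(C)(C)C)c1ccc(OC)cc1
F4 | step 4 | (13R,14Z)-enecarbamate, 3,19-O-isopropylidene-15-[N-Boc-N-(4-methoxyphenyl)amino]-16-methyl side chain on the labd-8(17),14-diene core | C=C1CC[C@@H]2[C@]3(C)COC(C)(C)O[C@@H]3CC[C@@]2(C)[C@@H]1CC[C@@H](C)/C=C\N(C(=O)OC(C)(C)C)c1ccc(OC)cc1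
F5 | step 4 | (3R,4R,5S,9R,10S,13R)-3,19-dihydroxylabd-8(17)-en-15-al | C=C1CC[C@@H]2[C@](C)(CO)[C@H](O)CC[C@@]2(C)[C@@H]1CC[C@@H](C)CC=O
F6 | step 4 | (3R,4R,5S,9R,10S,13R)-3,19-dihydroxylabd-8(17)-en-15-oic acid | C=C1CC[C@@H]2[C@](C)(CO)[C@H](O)CC[C@@]2(C)[C@@H]1CC[C@@H](C)CC(=O)O
F7 | step 6 | 19-O-tert-butyldimethylsilyl ether of 7 | C=C1CC[C@@H]2[C@](C)(CO[Si](C)(C)C(C)(C)C)[C@H](O)CC[C@@]2(C)[C@@H]1CC[C@@H](C)CC(=O)N(C)C
F8 | step 6 | 3-O-(methylsulfanyl)thiocarbonyl (xanthate) derivative of F7 | C=C1CC[C@@H]2[C@](C)(CO[Si](C)(C)C(C)(C)C)[C@H](OC(=S)SC)CC[C@@]2(C)[C@@H]1CC[C@@H](C)CC(=O)N(C)C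
F9 | step 6 | 19-O-tert-butyldimethylsilyl ether of 10 | C=C1CC[C@@H]2[C@](C)(CO[Si](C)(C)C(C)(C)C)CCC[C@@]2(C)[C@@H]1CC[C@@H](C)CC(=O)N(C)C
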